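## Retrosynthetic overview

1. Feature: the side-chain alkene carbon bearing CH3 (C6'), C7'H=, C8'H2, C9'H2, the carbinol carbon C10' and its oxygen map onto C6, C5, C4, C3, C2 and O1 of a six-membered 2,2-disubstituted 3,4-dihydro-2H-pyran ring. Opening that ring at C6–O1 can deliver the E-C6'=C7' alkene and the free (S)-C10' carbinol together.
2. Disconnection A: butenolide C5=C1' by aldol addition of C5-lithiated 4-methoxy-3-methylfuran-2(5H)-one to the C1' aldehyde, dehydration and O-demethylation.
3. Disconnection B (key): C5'–C6' and C6'–CH3 by 1,2-shift of an alkyl group in a mixed alkyl(alkenyl)cuprate made from a 6-stannyl dihydropyran and an alkyl iodide, with ring opening and methylation by MeI.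
4. Fragments: the stannane from (R)-linalool (vinyl arm to the 3-(furan-3-yl)propyl chain; prenyl arm to ring C3–C6 through a lactol, methoxymethylene Wittig, anomeric sulfone and stannylation–elimination); the iodide from methyl (R)-3-hydroxy-2-methylpropanoate by two-carbon extension.
5. Ring order: the furan is bought; the butenolide ring is closed in step 15; the oxane ring is closed in step 7, made into the dihydropyran in step 8 and opened again in step 17.

Key step: step 17

Assumption: commercial (R)-linalool and methyl (R)-3-hydroxy-2-methylpropanoate are taken as single enantiomers, since C10' and C2' of the target come from them with all four bonds intact; primed locants count the side chain from the butenolide.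

## Route

Step 1
Reactants: 1 (R)-linalool
Product: 3 (R)-3,7-dimethyloct-6-ene-1,3-diol, via B-alkyl-9-BBN adduct 2 (not isolated)
Conditions: 9-BBN (2.2 equiv), THF, 0 °C → rt; then aq. NaOH, 30% H2O2, 0 °C → rt
Reagents that add atoms: hydrogen peroxide, OO
Why: Brown hydroboration–oxidation: 9-BBN puts boron on the terminal carbon of the monosubstituted vinyl group far faster than it attacks the trisubstituted alkene, and the quaternary stereocentre keeps its configuration because none of its bonds is touched.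

Step 2
Reactants: 3 (R)-3,7-dimethyloct-6-ene-1,3-diol
Product: 4 (R)-3-hydroxy-3,7-dimethyloct-6-en-1-yl 4-methylbenzenesulfonate
Conditions: TsCl (1.05 equiv), Et3N, DMAP (cat.), CH2Cl2, 0 °C
Reagents that add atoms: 4-toluenesulfonyl chloride, Cc1ccc(cc1)S(Cl)(=O)=O
Why: Sulfonate ester formation is selective for the unhindered primary hydroxyl, the tertiary one being too crowded to react with TsCl at 0 °C.

Step 3
Reactants: 5 furan-3-ylmethanol
Product: 6 3-(chloromethyl)furan
Conditions: SOCl2, pyridine, Et2O, 0 °C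
Reagents that add atoms: thionyl chloride, O=S(Cl)Cl
Why: Deoxychlorination through the chlorosulfite, with pyridine as HCl scavenger, should give the primary furylmethyl chloride without exposing the furan to free acid.

Step 4
Reactants: 4 (R)-3-hydroxy-3,7-dimethyloct-6-en-1-yl 4-methylbenzenesulfonate; 6 3-(chloromethyl)furan
Product: 8 (S)-1-(furan-3-yl)-4,8-dimethylnon-7-en-4-ol, via furylmethyl Grignard reagent 7 (not isolated)
Conditions: 6, Mg, THF, 0 °C (gives 7, 3 equiv); then 4, Li2CuCl4 (5 mol %), THF, −78 → 0 °C; aq. work-up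
Reagents that add atoms: none
Why: Li2CuCl4-catalysed sp3–sp3 cross-coupling of a Grignard reagent with a primary tosylate joins the furylmethyl CH2 to C1 of the chain; one equivalent of 7 is spent on the tertiary O–H, and the change of descriptor from R to S reflects only a change in substituent ranking.

Step 5
Reactants: 8 (S)-1-(furan-3-yl)-4,8-dimethylnon-7-en-4-ol
Product: 10 (5S)-5-[3-(furan-3-yl)propyl]-5-methyltetrahydrofuran-2-ol (anomer mixture), via triol 9 (not isolated)
Conditions: OsO4 (2 mol %), NMO, acetone–H2O, rt; then NaIO4, THF–H2O, 0 °C → rt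
Reagents that add atoms: osmium tetroxide, O=[Os](=O)(=O)=O, its oxygen resupplied by N-methylmorpholine N-oxide, C[N+]1([O-])CCOCC1
Why: Catalytic OsO4 dihydroxylation picks the electron-rich trisubstituted alkene over the aromatic furan, and periodate glycol cleavage (Lemieux–Johnson type sequence) gives the 4-hydroxy aldehyde, which closes onto the tertiary hydroxyl as the five-membered lactol.

Step 6
Reactants: 10 (5S)-5-[3-(furan-3-yl)propyl]-5-methyltetrahydrofuran-2-ol
Product: 11 (4S)-1-(furan-3-yl)-8-methoxy-4-methyloct-7-en-4-ol (E/Z mixture)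
Conditions: Ph3P(CH2OMe)Cl (3 equiv), KN(SiMe3)2 (3 equiv), THF, 0 °C → rt
Reagents that add atoms: (methoxymethyl)triphenylphosphonium chloride, COC[P+](c1ccccc1)(c1ccccc1)c1ccccc1.[Cl-]
Why: Wittig methoxymethylenation of the open hydroxy aldehyde form of the lactol adds the one carbon needed for a six-membered ring, the excess ylide covering deprotonation of the lactol hydroxyl.

Step 7
Reactants: 11 (4S)-1-(furan-3-yl)-8-methoxy-4-methyloct-7-en-4-ol
Product: 13 (6S)-6-[3-(furan-3-yl)propyl]-6-methyl-2-(phenylsulfonyl)tetrahydro-2H-pyran (C2 epimers), via 2-methoxytetrahydropyran acetal 12 (not isolated)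
Conditions: PhSO2H (2 equiv), CaCl2, CH2Cl2, rt
Reagents that add atoms: benzenesulfinic acid, OS(=O)c1ccccc1
Why: Acid-catalysed addition of the tertiary hydroxyl to the protonated enol ether closes the oxane as its methyl acetal (six-membered ring through an oxocarbenium ion), and the same acid exchanges methoxide for sulfinate at the anomeric carbon (anomeric sulfone formation); C6 is untouched and the C2 epimers converge in step 8.

Step 8
Reactants: 13 (6S)-6-[3-(furan-3-yl)propyl]-6-methyl-2-(phenylsulfonyl)tetrahydro-2H-pyran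
Product: 15 tributyl{(2S)-2-[3-(furan-3-yl)propyl]-2-methyl-3,4-dihydro-2H-pyran-6-yl}stannane, via stannylated sulfone 14 (not isolated)
Conditions: n-BuLi (1.05 equiv), THF, −78 °C; Bu3SnCl, −78 °C → rt; then i-Pr2NEt, toluene, 80 °C; chromatography on Et3N-treated silica
Reagents that add atoms: tributyltin chloride, CCCC[Sn](Cl)(CCCC)CCCC
Why: Deprotonation α to sulfone and oxygen at −78 °C is much faster than metalation of a furan C–H, the carbanion is stannylated by Bu3SnCl, and base-assisted β-elimination of benzenesulfinic acid should give the endocyclic enol ether with tin on C6 (sulfone-based synthesis of 1-stannyl cyclic enol ethers).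

Step 9
Reactants: 16 methyl (R)-3-hydroxy-2-methylpropanoate
Product: 17 methyl (R)-3-[(tert-butyldimethylsilyl)oxy]-2-methylpropanoate
Conditions: TBSCl, imidazole, CH2Cl2, rt
Reagents that add atoms: tert-butyldimethylsilyl chloride, CC(C)(C)[Si](C)(C)Cl
Why: Silyl ether formation on the primary hydroxyl under imidazole catalysis; this weak base does not enolise the α-stereocentre.

Step 10
Reactants: 17 methyl (R)-3-[(tert-butyldimethylsilyl)oxy]-2-methylpropanoate
Product: 18 (S)-3-[(tert-butyldimethylsilyl)oxy]-2-methylpropan-1-ol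
Conditions: i-Bu2AlH (2.5 equiv), CH2Cl2, −78 → 0 °C
Reagents that add atoms: none
Why: Hydride reduction of the ester to the primary alcohol with i-Bu2AlH proceeds without enolisation; the descriptor changes from R to S only because CH2OTBS now outranks CH2OH.

Step 11
Reactants: 18 (S)-3-[(tert-butyldimethylsilyl)oxy]-2-methylpropan-1-ol
Product: 20 ethyl (S,E)-5-[(tert-butyldimethylsilyl)oxy]-4-methylpent-2-enoate, via aldehyde 19 (not isolated)
Conditions: (COCl)2, DMSO, CH2Cl2, −78 °C; Et3N, −78 → 0 °C; then Ph3P=CHCO2Et, rt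
Reagents that add atoms: ethyl (triphenylphosphoranylidene)acetate, CCOC(=O)C=P(c1ccccc1)(c1ccccc1)c1ccccc1
Why: Swern oxidation followed by Wittig olefination with the stabilised ylide in the same flask traps the epimerisable α-methyl aldehyde as soon as it forms and gives the E-enoate, whose geometry no longer matters after step 12.

Step 12
Reactants: 20 ethyl (S,E)-5-[(tert-butyldimethylsilyl)oxy]-4-methylpent-2-enoate
Product: 21 ethyl (S)-5-[(tert-butyldimethylsilyl)oxy]-4-methylpentanoate
Conditions: H2 (1 atm), 10% Pd/C, EtOAc, rt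
Reagents that add atoms: none
Why: Heterogeneous catalytic hydrogenation saturates the conjugated alkene while the silyl ether and the ester are inert in EtOAc.

Step 13
Reactants: 21 ethyl (S)-5-[(tert-butyldimethylsilyl)oxy]-4-methylpentanoate
Product: 22 (S)-5-[(tert-butyldimethylsilyl)oxy]-4-methylpentan-1-ol
Conditions: i-Bu2AlH (2.5 equiv), CH2Cl2, −78 → 0 °C
Reagents that add atoms: none
Why: i-Bu2AlH reduction of the ethyl ester gives the primary alcohol and leaves the TBS ether in place.

Step 14
Reactants: 22 (S)-5-[(tert-butyldimethylsilyl)oxy]-4-methylpentan-1-ol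
Product: 23 (S)-tert-butyl[(5-iodo-2-methylpentyl)oxy]dimethylsilane
Conditions: I2, PPh3, imidazole, CH2Cl2, 0 °C → rt
Reagents that add atoms: iodine, II
Why: Appel-type iodination converts the primary alcohol by SN2 displacement of the oxyphosphonium group, with the remote stereocentre unaffected.

Step 15
Reactants: 24 ethyl 2-methyl-3-oxobutanoate
Product: 26 4-hydroxy-3-methylfuran-2(5H)-one, via 4-bromo ester 25 (not isolated)
Conditions: Br2, CHCl3, 0 °C → rt, 16 h; then neat, 130 °C
Reagents that add atoms: none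
Why: Ketone bromination, equilibrated by the HBr formed to the 4-bromo isomer, followed by thermal O-alkylative lactonisation with loss of bromoethane is the classical tetronic acid synthesis.

Step 16
Reactants: 26 4-hydroxy-3-methylfuran-2(5H)-one
Product: 27 4-methoxy-3-methylfuran-2(5H)-one
Conditions: Me2SO4, K2CO3, acetone, reflux
Reagents that add atoms: dimethyl sulfate, COS(=O)(=O)OC
Why: Williamson-type O-methylation of the vinylogous acid gives the 4-methoxy butenolide, the conjugated vinylogous-ester isomer being the favoured product.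

Step 17
Reactants: 15 tributyl{(2S)-2-[3-(furan-3-yl)propyl]-2-methyl-3,4-dihydro-2H-pyran-6-yl}stannane; 23 (S)-tert-butyl[(5-iodo-2-methylpentyl)oxy]dimethylsilane
Product: 33 (4S,7E,12S)-13-[(tert-butyldimethylsilyl)oxy]-1-(furan-3-yl)-4,8,12-trimethyltridec-7-en-4-ol, via alkyllithium 28 (not isolated), via alkylcopper 29 (not isolated), via 6-lithiodihydropyran 30 (not isolated), via lithium alkyl(alkenyl)cuprate 31 (not isolated), via ring-opened alkenylcopper alkoxide 32 (not isolated)
Conditions: 23, t-BuLi (2.0 equiv), Et2O–pentane, −78 °C; CuBr·SMe2 (1.0 equiv), Me2S–Et2O, −78 → −40 °C; then 30 [from 15, n-BuLi (1.0 equiv), THF, −78 °C], −78 °C → rt; MeI (excess), −20 °C → rt; aq. NH3 work-up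
Reagents that add atoms: iodomethane, CI
Why: Tin–lithium exchange on 15 and iodine–lithium exchange on 23 give 30 and 28, which with CuBr·SMe2 assemble the cuprate 31; on warming, the alkyl ligand shifts from copper to C6 anti to the C6–O1 bond (inversion at the alkenyl carbon), the ring oxygen leaves as the tertiary lithium alkoxide, and the resulting alkoxide-ligated alkenylcopper 32 is methylated by MeI with retention. The closest known reaction type is the 1,2-metalate rearrangement of α-alkoxyalkenyl cuprates made from 5-lithio-2,3-dihydrofurans and 6-lithio-3,4-dihydro-2H-pyrans, followed by alkylation of the alkenylcopper. No ring is closed: the dihydropyran is opened, and the step forms the CH2–C(sp2) and C(sp2)–CH3 bonds. No stereocentre is created; ring C2 keeps all four bonds (the bond broken is C6–O1) and emerges as the (S)-carbinol, and the methyl-bearing centre of 23 lies three carbons from the metalated carbon. The step needs E geometry, which the ring secures because O1 and C4 are held cis across C5=C6, so the anti shift places the incoming chain trans to C4 and copper, then methyl, cis to it. It also needs the furan C–H bonds left alone, which is secured by making 30 through exchange with exactly one equivalent of n-BuLi at −78 °C and binding it to copper before warming.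

Step 18
Reactants: 33 (4S,7E,12S)-13-[(tert-butyldimethylsilyl)oxy]-1-(furan-3-yl)-4,8,12-trimethyltridec-7-en-4-ol
Product: 34 (2S,6E,10S)-13-(furan-3-yl)-2,6,10-trimethyltridec-6-ene-1,10-diol
Conditions: Bu4NF, THF, 0 °C → rt
Reagents that add atoms: none
Why: Fluoride-induced desilylation cleaves the primary TBS ether with no effect on the alkene, the furan or the tertiary alcohol.

Step 19
Reactants: 34 (2S,6E,10S)-13-(furan-3-yl)-2,6,10-trimethyltridec-6-ene-1,10-diol
Product: 35 (2S,6E,10S)-13-(furan-3-yl)-10-hydroxy-2,6,10-trimethyltridec-6-enal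
Conditions: Dess–Martin periodinane, NaHCO3, CH2Cl2, 0 °C → rt; used at once
Reagents that add atoms: none
Why: Dess–Martin oxidation under NaHCO3 buffer converts only the primary alcohol, the tertiary one having no carbinol hydrogen, and is mild enough to preserve the α-methyl stereocentre.

Step 20
Reactants: 35 (2S,6E,10S)-13-(furan-3-yl)-10-hydroxy-2,6,10-trimethyltridec-6-enal; 27 4-methoxy-3-methylfuran-2(5H)-one
Product: 37 5-[(2S,6E,10S)-13-(furan-3-yl)-1,10-dihydroxy-2,6,10-trimethyltridec-6-en-1-yl]-4-methoxy-3-methylfuran-2(5H)-one (mixture at C5 and C1'), via lithiated tetronate 36 (not isolated)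
Conditions: 27 (2.5 equiv), LiN(i-Pr)2 (2.5 equiv), THF, −78 °C; then 35, −78 °C; aq. work-up
Reagents that add atoms: none
Why: Aldol addition of the C5-lithiated methyl tetronate (a 2-oxidofuran) to the aldehyde at −78 °C; the excess nucleophile absorbs the tertiary O–H, and the two new stereocentres need no control because both become sp2 in step 21.

Step 21
Reactants: 37 5-[(2S,6E,10S)-13-(furan-3-yl)-1,10-dihydroxy-2,6,10-trimethyltridec-6-en-1-yl]-4-methoxy-3-methylfuran-2(5H)-one
Product: 39 (5Z)-5-[(2S,6E,10S)-13-(furan-3-yl)-10-hydroxy-2,6,10-trimethyltridec-6-en-1-ylidene]-4-methoxy-3-methylfuran-2(5H)-one, via acetate 38 (not isolated)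
Conditions: Ac2O (1.5 equiv), Et3N, DMAP (cat.), CH2Cl2, 0 °C; then DBU, rt
Reagents that add atoms: none
Why: Acetylation of the secondary carbinol (the tertiary alcohol is too hindered under these conditions) and DBU-induced E1cB elimination through the aromatic furanolate should give the ylidene, the Z isomer with the chain syn to the ring oxygen and away from the 4-methoxy group being thermodynamically preferred.

Step 22
Reactants: 39 (5Z)-5-[(2S,6E,10S)-13-(furan-3-yl)-10-hydroxy-2,6,10-trimethyltridec-6-en-1-ylidene]-4-methoxy-3-methylfuran-2(5H)-one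
Product: 40 (5Z)-5-[(2S,6E,10S)-13-(furan-3-yl)-10-hydroxy-2,6,10-trimethyltridec-6-en-1-ylidene]-4-hydroxy-3-methylfuran-2(5H)-one (CNP0217216.2)
Conditions: LiCl, DMSO, 60 °C; then cold 0.5 M HCl
Reagents that add atoms: none
Why: SN2 O-demethylation of the vinylogous methyl ester by chloride in DMSO (Krapcho-type dealkylation) liberates the tetronic acid, which is protonated in a brief cold acidic work-up that the furan and the tertiary alcohol tolerate.

## Compound list

1 | (R)-linalool, (3R)-3,7-dimethylocta-1,6-dien-3-ol | C=C[C@](C)(O)CCC=C(C)C | starting material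
2 | (3S)-1-(9-borabicyclo[3.3.1]nonan-9-yl)-3,7-dimethyloct-6-en-3-ol (same spatial arrangement as 1) | B1(CC[C@](C)(O)CCC=C(C)C)C2CCCC1CCC2 | intermediate (not isolated)
3 | (R)-3,7-dimethyloct-6-ene-1,3-diol | OCC[C@](C)(O)CCC=C(C)C | intermediate
4 | (R)-3-hydroxy-3,7-dimethyloct-6-en-1-yl 4-methylbenzenesulfonate | Cc1ccc(cc1)S(=O)(=O)OCC[C@](C)(O)CCC=C(C)C | intermediate
5 | furan-3-ylmethanol | OCc1ccoc1 | starting material
6 | 3-(chloromethyl)furan | ClCc1ccoc1 | intermediate
7 | (furan-3-ylmethyl)magnesium chloride | Cl[Mg]Cc1ccoc1 | intermediate (not isolated)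
8 | (S)-1-(furan-3-yl)-4,8-dimethylnon-7-en-4-ol | CC(C)=CCC[C@@](C)(O)CCCc1ccoc1 | intermediate
9 | (6S)-9-(furan-3-yl)-2,6-dimethylnonane-2,3,6-triol (C3 epimers) | CC(C)(O)C(O)CC[C@@](C)(O)CCCc1ccoc1 | intermediate (not isolated)
10 | (5S)-5-[3-(furan-3-yl)propyl]-5-methyltetrahydrofuran-2-ol (anomers) | OC1CC[C@](C)(CCCc2ccoc2)O1 | intermediate
11 | (4S)-1-(furan-3-yl)-8-methoxy-4-methyloct-7-en-4-ol (E/Z) | COC=CCC[C@@](C)(O)CCCc1ccoc1 | intermediate
12 | (6S)-6-[3-(furan-3-yl)propyl]-2-methoxy-6-methyltetrahydro-2H-pyran (C2 epimers) | COC1CCC[C@](C)(CCCc2ccoc2)O1 | intermediate (not isolated)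
13 | (6S)-6-[3-(furan-3-yl)propyl]-6-methyl-2-(phenylsulfonyl)tetrahydro-2H-pyran (C2 epimers) | O=S(=O)(c1ccccc1)C1CCC[C@](C)(CCCc2ccoc2)O1 | intermediate
14 | tributyl[(6S)-6-[3-(furan-3-yl)propyl]-6-methyl-2-(phenylsulfonyl)tetrahydro-2H-pyran-2-yl]stannane | CCCC[Sn](CCCC)(CCCC)C1(S(=O)(=O)c2ccccc2)CCC[C@](C)(CCCc2ccoc2)O1 | intermediate (not isolated)
15 | tributyl{(2S)-2-[3-(furan-3-yl)propyl]-2-methyl-3,4-dihydro-2H-pyran-6-yl}stannane | CCCC[Sn](CCCC)(CCCC)C1=CCC[C@](C)(CCCc2ccoc2)O1 | intermediate
16 | methyl (R)-3-hydroxy-2-methylpropanoate | OC[C@@H](C)C(=O)OC | starting material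
17 | methyl (R)-3-[(tert-butyldimethylsilyl)oxy]-2-methylpropanoate | CC(C)(C)[Si](C)(C)OC[C@@H](C)C(=O)OC | intermediate
18 | (S)-3-[(tert-butyldimethylsilyl)oxy]-2-methylpropan-1-ol | CC(C)(C)[Si](C)(C)OC[C@@H](C)CO | intermediate
19 | (R)-3-[(tert-butyldimethylsilyl)oxy]-2-methylpropanal | CC(C)(C)[Si](C)(C)OC[C@@H](C)C=O | intermediate (not isolated)
20 | ethyl (S,E)-5-[(tert-butyldimethylsilyl)oxy]-4-methylpent-2-enoate | CC(C)(C)[Si](C)(C)OC[C@@H](C)/C=C/C(=O)OCC | intermediate
21 | ethyl (S)-5-[(tert-butyldimethylsilyl)oxy]-4-methylpentanoate | CC(C)(C)[Si](C)(C)OC[C@@H](C)CCC(=O)OCC | intermediate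
22 | (S)-5-[(tert-butyldimethylsilyl)oxy]-4-methylpentan-1-ol | CC(C)(C)[Si](C)(C)OC[C@@H](C)CCCO | intermediate
23 | (S)-tert-butyl[(5-iodo-2-methylpentyl)oxy]dimethylsilane | CC(C)(C)[Si](C)(C)OC[C@@H](C)CCCI | intermediate
24 | ethyl 2-methyl-3-oxobutanoate | CCOC(=O)C(C)C(C)=O | starting material
25 | ethyl 4-bromo-2-methyl-3-oxobutanoate (racemic) | CCOC(=O)C(C)C(=O)CBr | intermediate (not isolated)
26 | 4-hydroxy-3-methylfuran-2(5H)-one | CC1=C(O)COC1=O | intermediate
27 | 4-methoxy-3-methylfuran-2(5H)-one | COC1=C(C)C(=O)OC1 | intermediate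
28 | {(4S)-5-[(tert-butyldimethylsilyl)oxy]-4-methylpentyl}lithium | CC(C)(C)[Si](C)(C)OC[C@@H](C)CCC[Li] | intermediate (not isolated)
29 | {(4S)-5-[(tert-butyldimethylsilyl)oxy]-4-methylpentyl}copper | CC(C)(C)[Si](C)(C)OC[C@@H](C)CCC[Cu] | intermediate (not isolated)
30 | {(2S)-2-[3-(furan-3-yl)propyl]-2-methyl-3,4-dihydro-2H-pyran-6-yl}lithium | [Li]C1=CCC[C@](C)(CCCc2ccoc2)O1 | intermediate (not isolated)
31 | lithium {(4S)-5-[(tert-butyldimethylsilyl)oxy]-4-methylpentyl}{(2S)-2-[3-(furan-3-yl)propyl]-2-methyl-3,4-dihydro-2H-pyran-6-yl}cuprate | [Li+].CC(C)(C)[Si](C)(C)OC[C@@H](C)CCC[Cu-]C1=CCC[C@](C)(CCCc2ccoc2)O1 | intermediate (not isolated)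
32 | lithium (4S,7Z,12S)-13-[(tert-butyldimethylsilyl)oxy]-8-cuprio-1-(furan-3-yl)-4,12-dimethyltridec-7-en-4-olate (copper cis to C6) | [Li+].CC(C)(C)[Si](C)(C)OC[C@@H](C)CCC/C([Cu])=C/CC[C@@](C)([O-])CCCc1ccoc1 | intermediate (not isolated)
33 | (4S,7E,12S)-13-[(tert-butyldimethylsilyl)oxy]-1-(furan-3-yl)-4,8,12-trimethyltridec-7-en-4-ol | CC(C)(C)[Si](C)(C)OC[C@@H](C)CCC/C(C)=C/CC[C@@](C)(O)CCCc1ccoc1 | intermediate
34 | (2S,6E,10S)-13-(furan-3-yl)-2,6,10-trimethyltridec-6-ene-1,10-diol | OC[C@@H](C)CCC/C(C)=C/CC[C@@](C)(O)CCCc1ccoc1 | intermediate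
35 | (2S,6E,10S)-13-(furan-3-yl)-10-hydroxy-2,6,10-trimethyltridec-6-enal | O=C[C@@H](C)CCC/C(C)=C/CC[C@@](C)(O)CCCc1ccoc1 | intermediate
36 | lithium 4-methoxy-3-methylfuran-2-olate | [Li+].[O-]c1occ(OC)c1C | intermediate (not isolated)
37 | 5-[(2S,6E,10S)-13-(furan-3-yl)-1,10-dihydroxy-2,6,10-trimethyltridec-6-en-1-yl]-4-methoxy-3-methylfuran-2(5H)-one (mixture at C5 and C1') | COC1=C(C)C(=O)OC1C(O)[C@@H](C)CCC/C(C)=C/CC[C@@](C)(O)CCCc1ccoc1 | intermediate
38 | (2S,6E,10S)-13-(furan-3-yl)-10-hydroxy-1-(3-methoxy-4-methyl-5-oxo-2,5-dihydrofuran-2-yl)-2,6,10-trimethyltridec-6-en-1-yl acetate | COC1=C(C)C(=O)OC1C(OC(C)=O)[C@@H](C)CCC/C(C)=C/CC[C@@](C)(O)CCCc1ccoc1 | intermediate (not isolated)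
39 | (5Z)-5-[(2S,6E,10S)-13-(furan-3-yl)-10-hydroxy-2,6,10-trimethyltridec-6-en-1-ylidene]-4-methoxy-3-methylfuran-2(5H)-one | CC1=C(OC)/C(=C/[C@@H](C)CCC/C(C)=C/CC[C@@](C)(O)CCCc2ccoc2)OC1=O | intermediate
40 | (5Z)-5-[(2S,6E,10S)-13-(furan-3-yl)-10-hydroxy-2,6,10-trimethyltridec-6-en-1-ylidene]-4-hydroxy-3-methylfuran-2(5H)-one | CC1=C(O)/C(=C/[C@@H](C)CCC/C(C)=C/CC[C@@](C)(O)CCCc2ccoc2)OC1=O | target

## Step count and risks

Total step count: 22.
Longest linear sequence: 13 steps from (R)-linalool (steps 1, 2, 4, 5, 6, 7, 8, 17, 18, 19, 20, 21, 22).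

Steps most likely to fail:

1. Step 17. The 1,2-shift in a six-membered α-alkoxyalkenyl cuprate is slower than in the five-membered series. Thermal decay of the cuprate (β-hydride loss, homocoupling), ligand scrambling to homocuprates, or proton capture by the alkenylcopper in place of methylation may therefore intervene before the sequence is complete. Fallback, setting out from 15 and 23 and returning at 33: 15 is converted to 30 as before (n-BuLi, THF, −78 °C) and alkylated directly with 23 (DMPU, −78 °C → rt) to give tert-butyl{[(2S)-5-{(2S)-2-[3-(furan-3-yl)propyl]-2-methyl-3,4-dihydro-2H-pyran-6-yl}-2-methylpentyl]oxy}dimethylsilane F1. F1 is then heated with MeMgBr and catalytic NiCl2(PPh3)2 in toluene. Nickel-catalysed cross-coupling of the enol ether C6–O1 bond with the methyl Grignard reagent proceeds with retention, so methyl arrives cis to C4, the chain stays trans, and the ring opens to 33.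

2. Step 8. Tin may be lost by protonolysis of the acid-labile α-alkoxyalkenylstannane during elimination or chromatography, and β-elimination of sulfinic acid from the crowded stannyl sulfone may stall. Fallback, setting out from 11 and returning at 15: hydrolysis of 11 (PPTS, acetone–H2O) should give (6S)-6-[3-(furan-3-yl)propyl]-6-methyltetrahydro-2H-pyran-2-ol F2. Fétizon oxidation (Ag2CO3 on kieselguhr, toluene, reflux) should give (6S)-6-[3-(furan-3-yl)propyl]-6-methyltetrahydro-2H-pyran-2-one F3. KN(SiMe3)2 in THF at −78 °C forms potassium (2S)-2-[3-(furan-3-yl)propyl]-2-methyl-3,4-dihydro-2H-pyran-6-olate F4, which is trapped with PhNTf2 as (2S)-2-[3-(furan-3-yl)propyl]-2-methyl-3,4-dihydro-2H-pyran-6-yl trifluoromethanesulfonate F5. Palladium-catalysed stannylation of F5 ((Bu3Sn)2, Pd(PPh3)4, LiCl, THF, 60 °C) then gives 15.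

3. Step 4. Homocoupling may occur while the furylmethyl Grignard reagent forms, the bond may form through C2 of the furan instead of the CH2 group, and the γ-tosyloxy alkoxide may close to an oxetane. Fallback, setting out from 6 and 4 and returning at 8: 6 with PhSO2Na (DMF, rt) should give 3-[(phenylsulfonyl)methyl]furan F6. n-BuLi (THF, −78 °C) converts it to [furan-3-yl(phenylsulfonyl)methyl]lithium F7, which is alkylated with tosylate 4 (THF–DMPU, −78 °C → rt; the stabilised carbanion does not deprotonate the tertiary hydroxyl) to give (4R)-1-(furan-3-yl)-4,8-dimethyl-1-(phenylsulfonyl)non-7-en-4-ol F8. Reductive desulfonylation (Na(Hg), Na2HPO4, MeOH, −20 °C) then gives 8.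

Further compounds

F1 | step 17 | tert-butyl{[(2S)-5-{(2S)-2-[3-(furan-3-yl)propyl]-2-methyl-3,4-dihydro-2H-pyran-6-yl}-2-methylpentyl]oxy}dimethylsilane | CC(C)(C)[Si](C)(C)OC[C@@H](C)CCCC1=CCC[C@](C)(CCCc2ccoc2)O1
F2 | step 8 | (6S)-6-[3-(furan-3-yl)propyl]-6-methyltetrahydro-2H-pyran-2-ol (anomers) | OC1CCC[C@](C)(CCCc2ccoc2)O1
F3 | step 8 | (6S)-6-[3-(furan-3-yl)propyl]-6-methyltetrahydro-2H-pyran-2-one | O=C1CCC[C@](C)(CCCc2ccoc2)O1
F4 | step 8 | potassium (2S)-2-[3-(furan-3-yl)propyl]-2-methyl-3,4-dihydro-2H-pyran-6-olate | [K+].[O-]C1=CCC[C@](C)(CCCc2ccoc2)O1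
F5 | step 8 | (2S)-2-[3-(furan-3-yl)propyl]-2-methyl-3,4-dihydro-2H-pyran-6-yl trifluoromethanesulfonate | FC(F)(F)S(=O)(=O)OC1=CCC[C@](C)(CCCc2ccoc2)O1
F6 | step 4 | 3-[(phenylsulfonyl)methyl]furan | O=S(=O)(Cc1ccoc1)c1ccccc1
F7 | step 4 | [furan-3-yl(phenylsulfonyl)methyl]lithium | [Li]C(c1ccoc1)S(=O)(=O)c1ccccc1
F8 | step 4 | (4R)-1-(furan-3-yl)-4,8-dimethyl-1-(phenylsulfonyl)non-7-en-4-ol (C1 epimers) | CC(C)=CCC[C@@](C)(O)CCC(c1ccoc1)S(=O)(=O)c1ccccc1
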